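**Retrosynthetic overview**
1. Target 10 ⇐ ketone 9 by removing three MOM ethers in the last step.
2. 9 ⇐ cyclopropanol 6 + aryl bromide 8: the Cβ–C(aryl) bond is made with the ketone β-carbon acting as a nucleophile (a ketone homoenolate unmasked on palladium from 6) against the aryl bromide carbon. In the conventional enone / aryl halide sense both carbons are electrophilic.
3. 6 ⇐ aryllithium 4 (from tris-MOM phloroglucinol 2) + cyclopropanone, released from hemiacetal 3.
4. 8 ⇐ 4-bromophenol 7 by double ortho-C-prenylation.
5. No ring is formed: both benzene rings are bought, and the cyclopropane arrives with 3 and is opened again in the key step.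

Assumption: the target has no stereocentre and no stereogenic double bond, so it is one achiral compound and no stereocontrol is needed. Anhydrous phloroglucinol and 1-ethoxycyclopropan-1-ol are taken as bought.

**Route**

Step 1
Reactants: 1 phloroglucinol (benzene-1,3,5-triol)
Product: 2 1,3,5-tris(methoxymethoxy)benzene
Conditions: NaH (3.6 equiv), MOMCl (3.6 equiv), DMF, 0 °C to rt
Reagents that add atoms: chloromethyl methyl ether (MOMCl), COCCl
Why: Williamson-type O-alkylation of the sodium phenoxides with the hard electrophile MOMCl in DMF goes at oxygen, and the three acetals then serve as ortho-directing groups and as base-stable, mildly acid-labile masks.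

Step 2
Reactants: 2 1,3,5-tris(methoxymethoxy)benzene, 3 1-ethoxycyclopropan-1-ol
Product: 6 1-[2,4,6-tris(methoxymethoxy)phenyl]cyclopropan-1-ol, via aryllithium 4 (not isolated), via bromomagnesium hemiacetalate 5 (not isolated)
Conditions: 2, n-BuLi (1.1 equiv), THF, 0 °C, 1 h; separately 3 (1.5 equiv), MeMgBr (1.5 equiv), THF, 0 °C; combine, 0 to 40 °C; then H2O, 0 °C
Reagents that add atoms: none
Why: Directed ortho-metalation lithiates the ring carbon flanked by two OMOM groups, and the aryllithium then undergoes 1,2-addition to the strained cyclopropanone that the magnesium hemiacetalate releases in equilibrium (cyclopropanone-hemiacetal addition); no stereocentre is formed.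

Step 3
Reactants: 7 4-bromophenol
Product: 8 4-bromo-2,6-bis(3-methylbut-2-en-1-yl)phenol
Conditions: NaH (2 × 1.1 equiv), prenyl bromide (2 × 1.1 equiv), toluene, 0 °C to rt
Reagents that add atoms: prenyl bromide (1-bromo-3-methylbut-2-ene), CC(C)=CCBr
Why: In toluene the sodium phenoxide reacts as a tight ion pair that alkylates at the ortho carbon (ortho-C-alkylation of a phenoxide, SN2 at the primary allylic carbon, then rearomatisation), the para position is blocked by bromine, and a second portion of base and bromide fills the other ortho position; a modest yield is expected and the mono-prenyl phenol can be recycled.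

Step 4
Reactants: 6 1-[2,4,6-tris(methoxymethoxy)phenyl]cyclopropan-1-ol, 8 4-bromo-2,6-bis(3-methylbut-2-en-1-yl)phenol
Product: 9 3-[4-hydroxy-3,5-bis(3-methylbut-2-en-1-yl)phenyl]-1-[2,4,6-tris(methoxymethoxy)phenyl]propan-1-one
Conditions: Pd(OAc)2 (5 mol %), XPhos (10 mol %), Cs2CO3 (3 equiv), toluene, 80 °C; pH 7 buffer work-up
Reagents that add atoms: none
Why: Zerovalent palladium formed from Pd(OAc)2/XPhos inserts into the C–Br bond of 8, the cyclopropanol binds as a palladium alkoxide and opens by strain-driven β-carbon elimination to a palladium ketone homoenolate, and reductive elimination joins its β-carbon to the aryl carbon (palladium-catalysed ring-opening cross-coupling of a cyclopropanol with an aryl bromide); the bulky biarylphosphine favours reductive elimination over β-hydride elimination, and the hindered 2,6-dialkylphenoxide and trisubstituted prenyl alkenes are poor partners for C–O coupling or Heck insertion.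

Step 5
Reactants: 9 3-[4-hydroxy-3,5-bis(3-methylbut-2-en-1-yl)phenyl]-1-[2,4,6-tris(methoxymethoxy)phenyl]propan-1-one
Product: 10 3-[4-hydroxy-3,5-bis(3-methylbut-2-en-1-yl)phenyl]-1-(2,4,6-trihydroxyphenyl)propan-1-one (4,2',4',6'-tetrahydroxy-3,5-diprenyldihydrochalcone)
Conditions: HCl (1.25 M in MeOH), 40 °C, monitored and stopped at full conversion
Reagents that add atoms: none
Why: Acid-catalysed transacetalisation to methanol (MOM ether cleavage) frees the three phenols, those ortho to the ketone fastest, while dilute acid and low temperature keep the prenyl alkenes from cyclising onto the neighbouring phenol to chromans; the product is achiral.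

**Compound list**
1 | phloroglucinol (benzene-1,3,5-triol) | Oc1cc(O)cc(O)c1 | starting material
2 | 1,3,5-tris(methoxymethoxy)benzene | COCOc1cc(OCOC)cc(OCOC)c1 | intermediate
3 | 1-ethoxycyclopropan-1-ol (cyclopropanone ethyl hemiacetal) | CCOC1(O)CC1 | starting material
4 | [2,4,6-tris(methoxymethoxy)phenyl]lithium | [Li]c1c(OCOC)cc(OCOC)cc1OCOC | intermediate (not isolated)
5 | bromomagnesium 1-ethoxycyclopropan-1-olate | CCOC1(O[Mg]Br)CC1 | intermediate (not isolated)
6 | 1-[2,4,6-tris(methoxymethoxy)phenyl]cyclopropan-1-ol | COCOc1cc(OCOC)c(C2(O)CC2)c(OCOC)c1 | intermediate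
7 | 4-bromophenol | Oc1ccc(Br)cc1 | starting material
8 | 4-bromo-2,6-bis(3-methylbut-2-en-1-yl)phenol | CC(C)=CCc1cc(Br)cc(CC=C(C)C)c1O | intermediate
9 | 3-[4-hydroxy-3,5-bis(3-methylbut-2-en-1-yl)phenyl]-1-[2,4,6-tris(methoxymethoxy)phenyl]propan-1-one | COCOc1cc(OCOC)c(C(=O)CCc2cc(CC=C(C)C)c(O)c(CC=C(C)C)c2)c(OCOC)c1 | intermediate
10 | 3-[4-hydroxy-3,5-bis(3-methylbut-2-en-1-yl)phenyl]-1-(2,4,6-trihydroxyphenyl)propan-1-one | CC(C)=CCc1cc(CCC(=O)c2c(O)cc(O)cc2O)cc(CC=C(C)C)c1O | target

**Step count and risk**

Total steps: 5. Longest linear sequence: 4 (steps 1, 2, 4, 5); step 3 is a one-step side branch that joins at step 4.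

Three steps most likely to fail:

Step 4 (highest risk). The cyclopropanol is hindered and electron-rich, so it may open under base to the propiophenone or give the aryl vinyl ketone by β-hydride elimination, and the free phenoxide slows oxidative addition. The fallback sets out from 8 and from 2 and comes back to the route at 10. Phenol 8 is protected (MOMCl, iPr2NEt, CH2Cl2) as 5-bromo-2-(methoxymethoxy)-1,3-bis(3-methylbut-2-en-1-yl)benzene F1. The ester homoenolate bis(3-ethoxy-3-oxopropyl)zinc F2 is generated from [(1-ethoxycyclopropyl)oxy]trimethylsilane and ZnCl2 in Et2O and cross-coupled with F1 (Pd(OAc)2, SPhos, THF/DMA, 50 °C) to give ethyl 3-[4-(methoxymethoxy)-3,5-bis(3-methylbut-2-en-1-yl)phenyl]propanoate F3. Aryllithium 4, made from 2 as in step 2, is added to F3 at −78 °C; the di-ortho-substituted ketone resists a second addition, giving 3-[4-(methoxymethoxy)-3,5-bis(3-methylbut-2-en-1-yl)phenyl]-1-[2,4,6-tris(methoxymethoxy)phenyl]propan-1-one F4. Methanolic HCl as in step 5 then removes all four MOM groups to give 10. The Cβ–aryl bond is still made from a homoenolate, but a preformed zinc one at the ester oxidation level, and the aryl ketone is made afterwards.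

Step 2. Cyclopropanone may be released too slowly or oligomerise, and the hindered aryllithium may act as a base. The fallback sets out from 2 and comes back at 6. Aryllithium 4 is added to 1,3-dichloroacetone at −78 °C to give 1,3-dichloro-2-[2,4,6-tris(methoxymethoxy)phenyl]propan-2-ol F5. Reductive 1,3-cyclisation with EtMgBr (excess) and catalytic FeCl3 in Et2O then closes the three-membered ring to 6. The ring is built on the arene rather than brought in as cyclopropanone.

Step 3. O-alkylation and mono/di mixtures may leave little pure 8. The fallback sets out from 7 and comes back at 8. Iodination (I2, KI, aqueous NH3) gives 4-bromo-2,6-diiodophenol F6. A double Stille coupling with tributyl(3-methylbut-2-en-1-yl)stannane (Pd(PPh3)4, DMF, 80 °C) reacts at the two C–I bonds in preference to C–Br and gives the linear prenyl groups of 8.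

**Further compounds**
F1 | step 4 | 5-bromo-2-(methoxymethoxy)-1,3-bis(3-methylbut-2-en-1-yl)benzene | COCOc1c(CC=C(C)C)cc(Br)cc1CC=C(C)C
F2 | step 4 | bis(3-ethoxy-3-oxopropyl)zinc | CCOC(=O)CC[Zn]CCC(=O)OCC
F3 | step 4 | ethyl 3-[4-(methoxymethoxy)-3,5-bis(3-methylbut-2-en-1-yl)phenyl]propanoate | CCOC(=O)CCc1cc(CC=C(C)C)c(OCOC)c(CC=C(C)C)c1
F4 | step 4 | 3-[4-(methoxymethoxy)-3,5-bis(3-methylbut-2-en-1-yl)phenyl]-1-[2,4,6-tris(methoxymethoxy)phenyl]propan-1-one | COCOc1cc(OCOC)c(C(=O)CCc2cc(CC=C(C)C)c(OCOC)c(CC=C(C)C)c2)c(OCOC)c1
F5 | step 2 | 1,3-dichloro-2-[2,4,6-tris(methoxymethoxy)phenyl]propan-2-ol | COCOc1cc(OCOC)c(C(O)(CCl)CCl)c(OCOC)c1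
F6 | step 3 | 4-bromo-2,6-diiodophenol | Oc1c(I)cc(Br)cc1I
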